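The ratio to watch is the charge of solid substrate over the most of it that the solution holds.

| flask | solid substrate | solid reagent | remark | time |
|---|---|---|---|---|
| amber | 0.15 M | 0.20 M | run made earlier |  |
| flask | 0.10 M | 0.200 M |  | 50 min |

amber run (percent of the solid substrate charged)

| time / min | target / % | solid substrate / % |
|---|---|---|
| 1.50 | 0 | 63.7 |
| 3.00 | 1.6 | 55.9 |
| 5.00 | 4.5 | 51.8 |
| 6.00 | 4.9 | 49.4 |
| 8.00 | 8.3 | 46.5 |
| 10.0 | 9.6 | 44.2 |

(standard deviation of a reading: 0.5 percentage points)

- given per volume of solution although it is solid: solid substrate, solid reagent
- what was read earlier has a scatter of 0.5 percentage points, one standard deviation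
- at the start none of the solid substrate is in solution
- at the start none of the solid reagent is in solution

1. the target standing at 50 min, as a percentage of the solid substrate charged
2. the change that raises the amount of target at 50 min, in percent of the solid substrate charged most ("none" if none brings more than 2 percentage points) (spring / dusk / dawn / noon / none)
3. amount of target at 50 min, in percent of the solid substrate charged, after spring

- spring: doubling the solubility of the solid reagent, all else as stated
- dusk: doubling the dissolution coefficient of the solid substrate, all else as stated
- dawn: doubling the solubility of the solid substrate, all else as stated
- noon: doubling the dissolution coefficient of the solid reagent, all else as stated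

In the amber run, what neither solid substrate nor target accounts for we take to be dissolved substrate: 45.7 % at 6.00 min and 46.2 % at 10.0 min. We read this level as a ceiling c of 0.0693 M, which makes the flask's ratio 1.44. Target in the amber run climbs at a steady r of 0.00171 M min⁻¹, so r/c gives a pseudo-first-order constant k of 0.0247 min⁻¹.

The flask's excess over c, divided by r, gives 17.9 min, the reserve time: while solid stands, the rate is zero-order, and afterwards it is first-order. With an endless reserve, the flask would reach 85.7 %. With no reserve, c decaying from the start would give 49.2 %. The reserve time is shorter than the 50 min asked, so the flask lies between them, and our reckoning gives 68.7 %.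

If the rate follows the partner's level, spring doubles k and halves the reserve time, giving 90.9 %. Dawn lifts the ceiling above the charge, giving 70.9 %.

The forecast, holding that “substrate solubility caps it”, gave 68 %, below ours, with spring reaching 88 %.

The flask gives 71.6 %, and spring raises it most, to 90.7 %.

    solid substrate ⇌ dissolved substrate, rate k1*(cs1 - [dissolved substrate]) while solid is left; crystals form when [dissolved substrate] > cs1 (solubility = 0.0690 M, k = 1.00 min⁻¹)
    dissolved substrate + partner → target (k = 0.420 M⁻¹ min⁻¹)
    solid reagent ⇌ partner, rate k3*(cs3 - [partner]) while solid is left; crystals form when [partner] > cs3 (solubility = 0.0700 M, k = 0.740 min⁻¹)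
    solid substrate + target → side product (k = 0.170 M⁻¹ min⁻¹)

In the flask, the half-turnover time of the dissolving of solid substrate is 1.27 min, against a half-life of dissolved substrate by the path to target of 25 min at 4.42 min. Solid substrate stands at 26.8 % at 5.00 min and 0 % at 25.0 min, on either side of the reserve time of 17.9 min. For the neighbour that is the same flask read at 3.0 h, the reserve time of 17.9 min gives 98.7 %, and that neighbour stands at 98.4 % of target.

The earlier runs and the new flask stem from a simulated flask from invented constants; noise was put on by code.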